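I began with the clock.

in all of them: free catalyst 2.8 mM

|  | starting material | second substrate | remark |
|---|---|---|---|
| north-west | 0.028 M | 0.056 M | run made earlier |
| north | 0.042 M | 0.056 M | run made earlier |
| flask | 0.056 M | 0.0560 M |  |

| run | time / h | target / % |
|---|---|---|
| north-west | 2.00 | 91 |
| north-west | 4.00 | 100 |
| north-west | 6.00 | 102 |
| north-west | 8.00 | 101 |
| north-west | 10.0 | 98 |
| north-west | 12.0 | 100 |
| north | 0.833 | 38 |
| north | 2.50 | 95 |
| north | 4.00 | 103 |
| north | 6.00 | 101 |
| north | 10.0 | 102 |
| north | 12.0 | 99 |

(each reading ± 2 percentage points)

1. apparent order in free catalyst when 30% of the starting material are converted (percent change of the rate of making target for one percent more free catalyst charged)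
2. apparent order in second substrate when 30% of the starting material are converted (percent change of the rate of making target for one percent more second substrate charged)

- the numbers in the tables scatter with a standard deviation of 2 percentage points
- what is bound to the catalyst counts as converted
- no earlier run changes the charge of free catalyst; that part of a forecast is a guess
- no earlier run changes the charge of second substrate; that part of a forecast is a guess

The bench rule I applied says that while the target climbs in a straight line, the catalyst works at a steady pace, so the rate is the catalyst charged times its turnovers per hour, whatever c(starting material) is, which is zero order in starting material. The first north reading, 38% of 0.042 M after 0.833 h, gave a rate of 0.0192 M h⁻¹, and dividing by the 2.8 mM of free catalyst gave the turnover frequency, target made per hour per catalyst charged, of 6.84 h⁻¹, a reading that carries the scatter of 2 percentage points.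

The rule would have finished the north-west charge in 1.46 h, yet that run read 91% at 2.00 h, and the north run's next stretch ran at 0.0144 M h⁻¹, slower than the first, so by these readings the north run's pace fell after its first reading. I therefore trusted the rule over the span of that first north reading, in which c(starting material) went from 0.042 M to 0.0260 M, although that span holds a single reading, so the straight climb there was my assumption. In the flask, 30% conversion leaves 0.0392 M, which is 0.933 of the north charge and inside that span, so I used the rule there. Taken at face value, it gave order 1 in free catalyst and, with c(second substrate) nowhere in it, order 0 in second substrate, though neither charge had been changed in any run, so both were guesses.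

The forecast gave 1 and 1.15, in its own words “The slowing tracks second substrate instead”, so we agreed on free catalyst and parted on second substrate.

The flask gave 0.74 in free catalyst and −0.056 in second substrate.

    starting material + free catalyst ⇌ catalyst intermediate A (K = 74.0 M⁻¹, k = 450 M⁻¹ min⁻¹)
    catalyst intermediate A → free catalyst + target (k = 0.290 min⁻¹)
    second substrate + free catalyst ⇌ catalyst intermediate B (K = 9.70 M⁻¹, k = 150 M⁻¹ min⁻¹)
    catalyst intermediate B → free catalyst + second product (k = 0.440 min⁻¹)
    2 catalyst intermediate A ⇌ resting dimer (K = 350 M⁻¹, k = 57.0 M⁻¹ min⁻¹)

Carried into the flask, 6.84 h⁻¹ on 2.8 mM for 1.20 h gave 41.1% of the starting material as target, and the flask held 45.0% at that time. At the start of the flask, starting material took up free catalyst 3.0 times as fast as second substrate did, each forward step taken alone, and at 1.20 h the flask held 19.5% of its catalyst as free catalyst, 39.7% as catalyst intermediate A, 9.02% as catalyst intermediate B and 31.7% as resting dimer, counted for the two catalysts each dimer holds.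

Readings and results stem from a simulated flask from invented constants, and the scatter is random.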